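**Plan**
- Retrosynthesis: the two free hydroxyls (O5–H, O4'–H) go back to a 5-O-methyl and a 4'-O-benzyl ether. Ring C is then cut at C4–C4a (Friedel–Crafts acylation), then at O1–C2 (oxa-Michael addition), and the alkynoate at C3–C4 (acetylide acylation) and C2≡C3 (Corey–Fuchs).
- Forward: ring A is made as 2,3,4,5-tetramethoxyphenol from 2,3,4-trimethoxybenzaldehyde (Dakin, methylation, formylation, Dakin). Ring B is carried as the arylpropiolate from syringaldehyde.
- The two halves are joined at O1–C2, the ester is saponified, and ring C (the pyranone) closes last by forming C4–C4a. One boron trichloride step then frees O5 and O4'.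
- Enabling feature: in ring A of the aryl ether the future C4a is the only hydrogen-bearing carbon. It sits between C8a (bearing O1) and C5 (bearing OMe) and is para to the C7 methoxy, so an acyl carbon C4 on the O1–C2=C3 tether has exactly one activated site to attack.
- Stereochemistry: the target has no stereocentre. The only stereo-element on the way is the C2=C3 geometry of the open-chain acid, set Z by anti addition of the phenoxide to the alkyne and lost in the aromatic pyranone.

Key step: step 10

Remark: the target is achiral, so no enantiomer has to be selected; compounds 15–18 are drawn as the Z isomers expected from anti addition, and any E isomer should converge on the same flavone in step 10.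

**Step 1**
Reactants: 1 2,3,4-trimethoxybenzaldehyde
Product: 3 2,3,4-trimethoxyphenol, via 2,3,4-trimethoxyphenyl formate 2 (not isolated)
Conditions: 30% aq. H2O2 (1.3 equiv), H2SO4 (cat.), MeOH, 0 °C → rt
Reagents that add atoms: hydrogen peroxide, OO
Why: Acid-catalysed Dakin (Baeyer–Villiger-type) oxidation, in which the aryl group carrying ortho and para methoxy donors migrates in the peroxide adduct and the resulting formate is methanolysed in the same flask.

**Step 2**
Reactants: 3 2,3,4-trimethoxyphenol
Product: 4 1,2,3,4-tetramethoxybenzene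
Conditions: MeI (1.5 equiv), K2CO3 (2 equiv), acetone, reflux
Reagents that add atoms: iodomethane, CI
Why: Williamson ether synthesis of an unhindered phenoxide with a methyl halide.

**Step 3**
Reactants: 4 1,2,3,4-tetramethoxybenzene
Product: 6 2,3,4,5-tetramethoxybenzaldehyde, via 1-[chloro(methoxy)methyl]-2,3,4,5-tetramethoxybenzene 5 (not isolated)
Conditions: Cl2CHOMe (1.2 equiv), TiCl4 (1.5 equiv), CH2Cl2, −10 → 0 °C; then ice-water
Reagents that add atoms: dichloromethyl methyl ether, COC(Cl)Cl; water, O
Why: Rieche formylation, a Friedel–Crafts reaction in which the two free ring positions are equivalent by symmetry and each is ortho and para to a methoxy group, so one aldehyde should result after hydrolysis.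

**Step 4**
Reactants: 6 2,3,4,5-tetramethoxybenzaldehyde
Product: 8 2,3,4,5-tetramethoxyphenol, via 2,3,4,5-tetramethoxyphenyl formate 7 (not isolated)
Conditions: 30% aq. H2O2 (1.2 equiv), H2SO4 (cat.), MeOH, 0 °C → rt, under Ar
Reagents that add atoms: hydrogen peroxide, OO
Why: The same acid-catalysed Dakin oxidation as in step 1, run cold and with little excess oxidant to spare the oxidation-prone phenol.

**Step 5**
Reactants: 9 syringaldehyde
Product: 10 4-(benzyloxy)-3,5-dimethoxybenzaldehyde
Conditions: BnBr (1.2 equiv), K2CO3 (2 equiv), DMF, 60 °C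
Reagents that add atoms: benzyl bromide, BrCc1ccccc1
Why: Williamson benzylation of the phenol, giving an ether that withstands butyllithium, carbonate base and hydroxide and is cleaved by BCl3 in the last step.

**Step 6**
Reactants: 10 4-(benzyloxy)-3,5-dimethoxybenzaldehyde
Product: 11 2-(benzyloxy)-5-(2,2-dibromoethenyl)-1,3-dimethoxybenzene
Conditions: CBr4 (2 equiv), PPh3 (4 equiv), CH2Cl2, 0 °C
Reagents that add atoms: carbon tetrabromide, BrC(Br)(Br)Br
Why: First stage of the Corey–Fuchs reaction, a Wittig olefination of the aldehyde by the dibromomethylene ylide formed in the flask.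

**Step 7**
Reactants: 11 2-(benzyloxy)-5-(2,2-dibromoethenyl)-1,3-dimethoxybenzene; 12 ethyl chloroformate
Product: 14 ethyl 3-[4-(benzyloxy)-3,5-dimethoxyphenyl]prop-2-ynoate, via lithium arylacetylide 13 (not isolated)
Conditions: n-BuLi (2.2 equiv), THF, −78 °C; then ClCO2Et (1.5 equiv), −78 → 0 °C
Reagents that add atoms: none
Why: Second stage of the Corey–Fuchs reaction (bromine–lithium exchange, Fritsch–Buttenberg–Wiechell shift and deprotonation) gives the lithium acetylide, which is C-acylated by the chloroformate.

**Step 8**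
Reactants: 8 2,3,4,5-tetramethoxyphenol; 14 ethyl 3-[4-(benzyloxy)-3,5-dimethoxyphenyl]prop-2-ynoate
Product: 15 ethyl (2Z)-3-[4-(benzyloxy)-3,5-dimethoxyphenyl]-3-(2,3,4,5-tetramethoxyphenoxy)prop-2-enoate
Conditions: Cs2CO3 (0.3 equiv), DMF, 60 °C, under Ar
Reagents that add atoms: none
Why: Base-catalysed oxa-Michael addition of the phenoxide to the β-carbon of the ynoate, in which anti addition should place the aryloxy group cis to the ester (Z).

**Step 9**
Reactants: 15 ethyl (2Z)-3-[4-(benzyloxy)-3,5-dimethoxyphenyl]-3-(2,3,4,5-tetramethoxyphenoxy)prop-2-enoate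
Product: 17 (2Z)-3-[4-(benzyloxy)-3,5-dimethoxyphenyl]-3-(2,3,4,5-tetramethoxyphenoxy)prop-2-enoic acid, via lithium (Z)-3-aryl-3-aryloxyacrylate 16 (not isolated)
Conditions: LiOH·H2O (3 equiv), THF/H2O (2:1), rt → 40 °C; then 1 M HCl, 0 °C, to pH 3
Reagents that add atoms: lithium hydroxide, [Li+].[OH-]
Why: Saponification of the ethyl ester at the acyl carbon, with the donor-substituted β-carbon a poor acceptor for hydroxide and a cold, brief acidification sparing the enol ether.

**Step 10**
Reactants: 17 (2Z)-3-[4-(benzyloxy)-3,5-dimethoxyphenyl]-3-(2,3,4,5-tetramethoxyphenoxy)prop-2-enoic acid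
Product: 19 4'-O-benzyl-5,6,7,8,3',5'-hexamethoxyflavone, via (Z)-3-aryl-3-aryloxyacryloyl chloride 18 (not isolated)
Conditions: (COCl)2 (1.3 equiv), DMF (cat.), CH2Cl2, 0 °C → rt; evaporate; SnCl4 (1.1 equiv), CH2Cl2, −78 → −20 °C; aq. NaHCO3
Reagents that add atoms: none
Why: Oxalyl chloride with catalytic DMF should convert the acid into the β-aryloxycinnamoyl chloride, and SnCl4 polarises it to an acylium-like carbon C4 held by the Z-configured O1–C2=C3 tether over the aryloxy ring; attack by the future C4a gives a Wheland intermediate that loses a proton, forming C4–C4a and the aromatic 4-pyranone. The closest known reaction type is the intramolecular Friedel–Crafts acylation of β-aryloxycinnamic acids to flavones (Ruhemann-type flavone synthesis). Ring C closes in a 6-exo-trig mode at the acyl carbon (the arene π bond being endocyclic), and no stereocentre is formed. Site selectivity is secured by the substrate, since the attacked carbon is the only CH of the tetramethoxyphenoxy ring and is ortho to O1, ortho to the future 5-OMe and para to the future 7-OMe. The alternative five-membered closure onto ring B (an indenone) needs the E isomer and is more strained, while Lewis-acid coordination to the push–pull carbonyl lowers the C2=C3 rotation barrier so that any E material is funnelled to the reactive Z form. Low temperature and the mild tin halide should keep the benzyl ether and all methyl ethers intact.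

**Step 11**
Reactants: 19 4'-O-benzyl-5,6,7,8,3',5'-hexamethoxyflavone
Product: 21 5,4'-dihydroxy-6,7,8,3',5'-pentamethoxyflavone, via O5,O4'-bis(dichloroboryl) flavone 20 (not isolated)
Conditions: BCl3 (1 M in CH2Cl2, 4 equiv), C6HMe5 (3 equiv), CH2Cl2, −78 → 0 °C; then 1 M HCl/THF, rt
Reagents that add atoms: none
Why: Lewis-acid ether cleavage with BCl3, in which chelation between C4=O and O5 directs demethylation to the peri methoxy group and the aryl benzyl ether is cleaved at −78 °C with pentamethylbenzene trapping the benzyl cation, while the unchelated methyl ethers should persist and the borates are hydrolysed on work-up.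

**Compound list**
1 | 2,3,4-trimethoxybenzaldehyde | COc1ccc(C=O)c(OC)c1OC | starting material
2 | 2,3,4-trimethoxyphenyl formate | O=COc1ccc(OC)c(OC)c1OC | intermediate (not isolated)
3 | 2,3,4-trimethoxyphenol | Oc1ccc(OC)c(OC)c1OC | intermediate
4 | 1,2,3,4-tetramethoxybenzene | COc1ccc(OC)c(OC)c1OC | intermediate
5 | 1-[chloro(methoxy)methyl]-2,3,4,5-tetramethoxybenzene | COC(Cl)c1cc(OC)c(OC)c(OC)c1OC | intermediate (not isolated)
6 | 2,3,4,5-tetramethoxybenzaldehyde | O=Cc1cc(OC)c(OC)c(OC)c1OC | intermediate
7 | 2,3,4,5-tetramethoxyphenyl formate | O=COc1cc(OC)c(OC)c(OC)c1OC | intermediate (not isolated)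
8 | 2,3,4,5-tetramethoxyphenol | Oc1cc(OC)c(OC)c(OC)c1OC | intermediate
9 | syringaldehyde (4-hydroxy-3,5-dimethoxybenzaldehyde) | COc1cc(C=O)cc(OC)c1O | starting material
10 | 4-(benzyloxy)-3,5-dimethoxybenzaldehyde | COc1cc(C=O)cc(OC)c1OCc1ccccc1 | intermediate
11 | 2-(benzyloxy)-5-(2,2-dibromoethenyl)-1,3-dimethoxybenzene | COc1cc(C=C(Br)Br)cc(OC)c1OCc1ccccc1 | intermediate
12 | ethyl chloroformate | CCOC(=O)Cl | starting material
13 | lithium [4-(benzyloxy)-3,5-dimethoxyphenyl]acetylide | [Li]C#Cc1cc(OC)c(OCc2ccccc2)c(OC)c1 | intermediate (not isolated)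
14 | ethyl 3-[4-(benzyloxy)-3,5-dimethoxyphenyl]prop-2-ynoate | CCOC(=O)C#Cc1cc(OC)c(OCc2ccccc2)c(OC)c1 | intermediate
15 | ethyl (2Z)-3-[4-(benzyloxy)-3,5-dimethoxyphenyl]-3-(2,3,4,5-tetramethoxyphenoxy)prop-2-enoate | CCOC(=O)/C=C(/c1cc(OC)c(OCc2ccccc2)c(OC)c1)Oc1cc(OC)c(OC)c(OC)c1OC | intermediate
16 | lithium (2Z)-3-[4-(benzyloxy)-3,5-dimethoxyphenyl]-3-(2,3,4,5-tetramethoxyphenoxy)prop-2-enoate | [Li+].[O-]C(=O)/C=C(/c1cc(OC)c(OCc2ccccc2)c(OC)c1)Oc1cc(OC)c(OC)c(OC)c1OC | intermediate (not isolated)
17 | (2Z)-3-[4-(benzyloxy)-3,5-dimethoxyphenyl]-3-(2,3,4,5-tetramethoxyphenoxy)prop-2-enoic acid | O=C(O)/C=C(/c1cc(OC)c(OCc2ccccc2)c(OC)c1)Oc1cc(OC)c(OC)c(OC)c1OC | intermediate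
18 | (2Z)-3-[4-(benzyloxy)-3,5-dimethoxyphenyl]-3-(2,3,4,5-tetramethoxyphenoxy)prop-2-enoyl chloride | O=C(Cl)/C=C(/c1cc(OC)c(OCc2ccccc2)c(OC)c1)Oc1cc(OC)c(OC)c(OC)c1OC | intermediate (not isolated)
19 | 4'-O-benzyl-5,6,7,8,3',5'-hexamethoxyflavone (2-[4-(benzyloxy)-3,5-dimethoxyphenyl]-5,6,7,8-tetramethoxy-4H-chromen-4-one) | COc1cc(-c2cc(=O)c3c(OC)c(OC)c(OC)c(OC)c3o2)cc(OC)c1OCc1ccccc1 | intermediate
20 | 5-[(dichloroboranyl)oxy]-2-{4-[(dichloroboranyl)oxy]-3,5-dimethoxyphenyl}-6,7,8-trimethoxy-4H-chromen-4-one | COc1cc(-c2cc(=O)c3c(OB(Cl)Cl)c(OC)c(OC)c(OC)c3o2)cc(OC)c1OB(Cl)Cl | intermediate (not isolated)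
21 | 5,4'-dihydroxy-6,7,8,3',5'-pentamethoxyflavone | COc1cc(-c2cc(=O)c3c(O)c(OC)c(OC)c(OC)c3o2)cc(OC)c1O | target

**Step count**
Total steps: 11. Longest linear sequence: 8 steps (steps 1–4, then 8–11); the syringaldehyde branch (steps 5–7) joins at step 8.

**Steps most likely to fail**

1. Step 10 (key step). What may go wrong: ring closure of E-configured acyl chloride onto ring B to a five-membered ketone, Lewis-acid loss of the benzyl group, or hydrolysis of the enol ether with decarboxylation before the acyl chloride is formed. The fallback builds ring C through the O1–C2 bond instead; it sets out from phenol 8 (with aldehyde 10) and returns at flavone 19. Phenol 8 is C-acetylated at its only free ring position (AcOH, BF3·OEt2, 90 °C, Friedel–Crafts acylation) to give 1-(2-hydroxy-3,4,5,6-tetramethoxyphenyl)ethanone F1. Claisen–Schmidt condensation of this ketone with aldehyde 10 (KOH, EtOH, rt) should give (2E)-3-[4-(benzyloxy)-3,5-dimethoxyphenyl]-1-(2-hydroxy-3,4,5,6-tetramethoxyphenyl)prop-2-en-1-one F2. Oxidative cyclisation of the 2'-hydroxychalcone with catalytic iodine in DMSO at 120 °C then gives 19.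

2. Step 8. What may go wrong: slow conjugate addition of the hindered phenoxide to the donor-substituted arylpropiolate, air oxidation of the electron-rich phenoxide, or base-mediated scrambling of the alkene geometry. The fallback replaces conjugate addition by a metal-catalysed vinyl C–O coupling; it sets out from alkynoate 14 and returns at ester 15. Hydroiodination of 14 (NaI, AcOH, 70 °C, anti addition) should give ethyl (2Z)-3-[4-(benzyloxy)-3,5-dimethoxyphenyl]-3-iodoprop-2-enoate F3. This is coupled with phenol 8 under Ullmann-type conditions (CuI, N,N-dimethylglycine, Cs2CO3, dioxane, 90 °C) with retention of geometry to give 15.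

3. Step 11. What may go wrong: over-demethylation next to the boron-bound oxygens (6-OMe, 3'/5'-OMe), C-benzylation of the product by an untrapped benzyl cation, or incomplete hydrolysis of the boron chelate. The fallback separates the two deprotections and avoids boron; it sets out from flavone 19 and returns at target 21. Hydrogenolysis (H2 1 atm, Pd/C, EtOAc/THF, rt, stopped at full conversion to spare C2=C3) should give 4'-hydroxy-5,6,7,8,3',5'-hexamethoxyflavone F4. Protic-acid 5-O-demethylation (conc. HCl, EtOH, reflux), which is selective for the methoxy group peri to the carbonyl in polymethoxyflavones, then gives 21.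

**Further compounds**
F1 | step 10 | 1-(2-hydroxy-3,4,5,6-tetramethoxyphenyl)ethanone | CC(=O)c1c(O)c(OC)c(OC)c(OC)c1OC
F2 | step 10 | (2E)-3-[4-(benzyloxy)-3,5-dimethoxyphenyl]-1-(2-hydroxy-3,4,5,6-tetramethoxyphenyl)prop-2-en-1-one | COc1cc(/C=C/C(=O)c2c(O)c(OC)c(OC)c(OC)c2OC)cc(OC)c1OCc1ccccc1
F3 | step 8 | ethyl (2Z)-3-[4-(benzyloxy)-3,5-dimethoxyphenyl]-3-iodoprop-2-enoate | CCOC(=O)/C=C(\I)c1cc(OC)c(OCc2ccccc2)c(OC)c1
F4 | step 11 | 4'-hydroxy-5,6,7,8,3',5'-hexamethoxyflavone | COc1cc(-c2cc(=O)c3c(OC)c(OC)c(OC)c(OC)c3o2)cc(OC)c1O
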